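**Retrosynthetic overview**

1. The target is the (S)-3-methylpentanoate of a 7-epi-eudesmane (trans-decalin; 10β-CH3, 5α-H, 4α-OH/4β-CH3, 9β-O-acyl, C7 side chain α). The acrylic acid is unmasked last from an isopropenyl group, and the C9 ester comes from a C9 ketone.
2. Ring A (C10–C1–C2–C3–C4–C5) is cut at C2–C3 together with the C4–O bond: hydrative cyclization of a 1,5-diene made of a C1=C2 vinyl group on C10 and a C3=C4 isopropenyl group on C5 of ring B.
3. Enabling feature: the C4 tertiary carbinol, whose methyl is axial and 1,3 to the C10 methyl, is what equatorial water capture of a C4 cation in a chair leaves behind; C5 and C10 of ring B carry the two arms trans-diequatorially.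
4. The diene is built on (R)-carvone, which supplies ring B (C5–C10), the C7 centre, the C10 methyl and the C9 oxygen, by conjugate addition at C5, aldol at C10 and dehydration.
5. Ring order: ring B from the chiral pool; ring A is the last ring closed (step 3).

Key step: step 3

Remark: eudesmane numbering and α/β descriptors (β = face of the C10 methyl) are used for the bicyclic compounds, and (S)-3-methylpentanoic acid is taken to be a purchasable building block.

**Route**

Step 1
Reactants: 1 (R)-(−)-carvone; 2 isopropenylmagnesium bromide; 3 acetaldehyde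
Product: 5 (2R,3S,5R)-2-(1-hydroxyethyl)-2-methyl-3,5-di(prop-1-en-2-yl)cyclohexan-1-one (both carbinol epimers), via bromomagnesium enolate 4 (not isolated)
Conditions: 2 (1.5 equiv), CuBr·SMe2 (10 mol %), THF, −78 → −40 °C; then 3 (3 equiv), −78 °C; aq NH4Cl
Reagents that add atoms: isopropenylmagnesium bromide (2), CC(=C)[Mg]Br; acetaldehyde (3), CC=O
Why: Copper-catalysed conjugate addition of the Grignard reagent should occur anti to the C5 isopropenyl group of carvone, and the regiodefined enolate should then add to acetaldehyde (aldol addition) anti to the new C3 substituent, which sets the quaternary carbon with its two-carbon arm trans to the C3 and cis to the C5 isopropenyl group, while the carbinol centre forms as a mixture that step 2 erases.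

Step 2
Reactants: 5 (2R,3S,5R)-2-(1-hydroxyethyl)-2-methyl-3,5-di(prop-1-en-2-yl)cyclohexan-1-one
Product: 6 (2S,3S,5R)-2-ethenyl-2-methyl-3,5-di(prop-1-en-2-yl)cyclohexan-1-one
Conditions: Martin sulfurane Ph2S[OC(CF3)2Ph]2 (1.5 equiv), CH2Cl2, 0 °C → rt
Reagents that add atoms: none
Why: Martin sulfurane dehydration (E2 through the alkoxysulfonium ion) can only remove a methyl hydrogen because the other neighbour of the carbinol is quaternary, so the terminal vinyl group should form under non-basic conditions that avoid retro-aldol cleavage.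

Step 3
Reactants: 6 (2S,3S,5R)-2-ethenyl-2-methyl-3,5-di(prop-1-en-2-yl)cyclohexan-1-one
Product: 7 4α-hydroxy-7-epi-eudesm-11-en-9-one (4R,5R,7R,10S; trans-decalin, 10β-CH3, 5α-H, 4β-CH3, C7 isopropenyl α and axial)
Conditions: [Pt{PhP(CH2CH2PPh2)2}(NCMe)](BF4)2 (10 mol %), H2O (5 equiv), Ph2NH (20 mol %), MeNO2/acetone, 25 → 40 °C
Reagents that add atoms: water, O
Why: Proposed new method: the electrophilic divalent platinum dication should bind the least substituted alkene (the C1=C2 vinyl group on C10), the terminal C3 of the C5 isopropenyl group then attacks C2 anti to the metal, water captures the resulting tertiary C4 cation, and the proton set free cleaves the C1–Pt bond, so that the diene is hydrated and cyclized at constant oxidation level with turnover of the metal. The closest known reaction types are the cation–olefin cyclizations of 1,5-dienes initiated at a terminal alkene by divalent platinum pincer dications and ended by a protic group with protodemetalation, and the PdCl2(MeCN)2-catalysed Cope rearrangement of 2-substituted 1,5-dienes, which passes through the same metallated cyclohexyl cation; new here are capture by external water and a vinyl group on a quaternary carbon. Ring A closes by C2–C3 bond formation in a 6-endo-trig mode through a chair in which the C10 and C5 arms are trans-diequatorial on ring B, so that only the trans-decalin can form. The single new stereocentre C4 is controlled by anti addition across C3=C4 in that chair: water enters equatorially on the α face, antiperiplanar to the new C2–C3 bond and remote from the axial C10 methyl group, which leaves the C4 methyl axial and the hydroxyl α (4R). The step needs selection among three alkenes and the avoidance of Grob-type fragmentation to a cyclodecadiene and of E1 loss from C4: only the monosubstituted vinyl group is a good ligand for the bulky dication, only the C5 isopropenyl group can reach C2 through a six-membered array, the strong C–Pt bond and the strain of the ten-membered diene disfavour fragmentation, and buffering by diphenylamine keeps the medium too weakly acidic to ionize the tertiary alcohol or protonate the C7 isopropenyl group.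

Step 4
Reactants: 7 4α-hydroxy-7-epi-eudesm-11-en-9-one
Product: 8 7-epi-eudesm-11-ene-4α,9β-diol (4R,5R,7R,9S,10S)
Conditions: Li (4 equiv), NH3(l)/THF, EtOH (2 equiv), −78 → −33 °C; NH4Cl
Reagents that add atoms: none
Why: Dissolving-metal reduction of the hindered C9 ketone should give the thermodynamically preferred equatorial 9β-alcohol, because the axial 9α-epimer would be 1,3-diaxial to the axial C7 isopropenyl group, while isolated alkenes and the tertiary alcohol are inert.

Step 5
Reactants: 9 (S)-3-methylpentanoic acid
Product: 10 (S)-3-methylpentanoyl chloride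
Conditions: (COCl)2 (1.2 equiv), DMF (cat.), CH2Cl2, 0 °C → rt; concentrate
Reagents that add atoms: oxalyl chloride, O=C(Cl)C(=O)Cl
Why: Vilsmeier-type activation converts the acid into its chloride, and the β-stereocentre is not enolisable and is retained.

Step 6
Reactants: 8 7-epi-eudesm-11-ene-4α,9β-diol; 10 (S)-3-methylpentanoyl chloride
Product: 11 9β-[(3S)-3-methylpentanoyloxy]-7-epi-eudesm-11-en-4α-ol
Conditions: 10 (1.3 equiv), pyridine (3 equiv), DMAP (10 mol %), CH2Cl2, 0 °C → rt
Reagents that add atoms: (S)-3-methylpentanoyl chloride (10), O=C(Cl)C[C@@H](C)CC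
Why: DMAP-catalysed acylation (nucleophilic catalysis) should take place only at the secondary equatorial C9 hydroxyl, since the tertiary C4 hydroxyl is inert under these conditions and no stereocentre is touched.

Step 7
Reactants: 11 9β-[(3S)-3-methylpentanoyloxy]-7-epi-eudesm-11-en-4α-ol
Product: 13 4α-hydroxy-9β-[(3S)-3-methylpentanoyloxy]-7-epi-eudesm-11(13)-en-12-al, via allylic alcohol 12 (not isolated)
Conditions: SeO2 (0.3 equiv), t-BuOOH (3 equiv), CH2Cl2, 0 °C → rt; then activated MnO2 (10 equiv), rt
Reagents that add atoms: selenium dioxide, O=[Se]=O; tert-butyl hydroperoxide, CC(C)(C)OO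
Why: Allylic oxidation with catalytic selenium dioxide (ene reaction then [2,3]-sigmatropic shift) should oxidise the methyl group of the only alkene, the 1,1-disubstituted isopropenyl unit, and manganese dioxide should converge the allylic alcohol to the 2-substituted acrolein without touching the saturated tertiary alcohol or the non-enolisable C7 centre.

Step 8
Reactants: 13 4α-hydroxy-9β-[(3S)-3-methylpentanoyloxy]-7-epi-eudesm-11(13)-en-12-al
Product: 14 4α-hydroxy-9β-[(3S)-3-methylpentanoyloxy]-7-epi-eudesm-11(13)-en-12-oic acid (4R,5R,7R,9S,10S; CNP0471281.1)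
Conditions: NaClO2 (3 equiv), NaH2PO4 (3 equiv), 2-methylbut-2-ene (10 equiv), t-BuOH/H2O, 0 °C → rt
Reagents that add atoms: sodium chlorite, [Na+].[O-]Cl=O
Why: Pinnick oxidation converts the enal to the acrylic acid under buffered, mildly acidic conditions that should spare the ester, the tertiary alcohol, the exocyclic alkene and the C7 centre, with 2-methylbut-2-ene scavenging hypochlorous acid.

**Compound list**

1 | (R)-(−)-carvone, (5R)-2-methyl-5-(prop-1-en-2-yl)cyclohex-2-en-1-one | CC1=CC[C@H](CC1=O)C(C)=C | starting material
2 | isopropenylmagnesium bromide (THF solution) | CC(=C)[Mg]Br | starting material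
3 | acetaldehyde | CC=O | starting material
4 | bromomagnesium (3S,5R)-2-methyl-3,5-di(prop-1-en-2-yl)cyclohex-1-en-1-olate | CC(=C)[C@H]1CC(O[Mg]Br)=C(C)[C@H](C(C)=C)C1 | intermediate
5 | (2R,3S,5R)-2-(1-hydroxyethyl)-2-methyl-3,5-di(prop-1-en-2-yl)cyclohexan-1-one (both carbinol epimers) | CC(=C)[C@H]1CC(=O)[C@@](C)(C(C)O)[C@H](C(C)=C)C1 | intermediate
6 | (2S,3S,5R)-2-ethenyl-2-methyl-3,5-di(prop-1-en-2-yl)cyclohexan-1-one | CC(=C)[C@H]1CC(=O)[C@@](C)(C=C)[C@H](C(C)=C)C1 | intermediate
7 | 4α-hydroxy-7-epi-eudesm-11-en-9-one (4R,5R,7R,10S) | CC(=C)[C@H]1CC(=O)[C@@]2(C)CCC[C@@](C)(O)[C@@H]2C1 | intermediate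
8 | 7-epi-eudesm-11-ene-4α,9β-diol (4R,5R,7R,9S,10S) | CC(=C)[C@H]1C[C@H](O)[C@@]2(C)CCC[C@@](C)(O)[C@@H]2C1 | intermediate
9 | (S)-3-methylpentanoic acid | OC(=O)C[C@@H](C)CC | starting material
10 | (S)-3-methylpentanoyl chloride | O=C(Cl)C[C@@H](C)CC | intermediate
11 | 9β-[(3S)-3-methylpentanoyloxy]-7-epi-eudesm-11-en-4α-ol | CC(=C)[C@H]1C[C@H](OC(=O)C[C@@H](C)CC)[C@@]2(C)CCC[C@@](C)(O)[C@@H]2C1 | intermediate
12 | 9β-[(3S)-3-methylpentanoyloxy]-7-epi-eudesm-11(13)-ene-4α,12-diol | C=C(CO)[C@H]1C[C@H](OC(=O)C[C@@H](C)CC)[C@@]2(C)CCC[C@@](C)(O)[C@@H]2C1 | intermediate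
13 | 4α-hydroxy-9β-[(3S)-3-methylpentanoyloxy]-7-epi-eudesm-11(13)-en-12-al | C=C(C=O)[C@H]1C[C@H](OC(=O)C[C@@H](C)CC)[C@@]2(C)CCC[C@@](C)(O)[C@@H]2C1 | intermediate
14 | 4α-hydroxy-9β-[(3S)-3-methylpentanoyloxy]-7-epi-eudesm-11(13)-en-12-oic acid (4R,5R,7R,9S,10S) | C=C(C(=O)O)[C@H]1C[C@H](OC(=O)C[C@@H](C)CC)[C@@]2(C)CCC[C@@](C)(O)[C@@H]2C1 | target

**Step count and risks**

Total step count: 8. Longest linear sequence: 7 (steps 1–4 and 6–8 from carvone; step 5 is a one-step side branch).

Steps most likely to fail:

1. Step 3 (proposed new method). The catalyst may stall at the alkylplatinum stage because protonolysis of the hindered C1–Pt bond is slow. The C4 cation may lose a proton instead of adding water. The acid released may ionize the isopropenyl groups. Fallback by known chemistry, from 4 back to 8: the enolate 4, generated as in step 1, is alkylated with 4-iodobut-1-ene (THF/HMPA, −40 → 0 °C) anti to the C3 substituent to give (2S,3S,5R)-2-(but-3-en-1-yl)-2-methyl-3,5-di(prop-1-en-2-yl)cyclohexan-1-one F1. Ring-closing metathesis between the butenyl and the adjacent isopropenyl group (second-generation Grubbs catalyst RuCl2(=CHPh)(H2IMes)(PCy3), CH2Cl2, 40 °C) closes ring A as 7-epi-eudesma-3,11-dien-9-one F2. Li/NH3 reduction as in step 4 gives 7-epi-eudesma-3,11-dien-9β-ol F3. mCPBA (1 equiv, NaHCO3, CH2Cl2, −20 °C) should epoxidise the trisubstituted ring alkene in preference to the 1,1-disubstituted isopropenyl group, from the α face opposite the axial C10 methyl, to give 3α,4α-epoxy-7-epi-eudesm-11-en-9β-ol F4. LiAlH4 (THF, reflux) delivers hydride to the secondary C3 and gives diol 8.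

2. Step 2. The β-hydroxy ketone with a quaternary α-carbon may undergo retro-aldol cleavage, or a 1,2-shift of acyl or methyl to the activated carbinol carbon may compete with elimination. Fallback, from 4 back to 6: the enolate 4 is added to phenyl vinyl sulfoxide as a vinyl cation equivalent (Michael addition, THF/HMPA, −40 → 0 °C; aq NH4Cl) to give (2S,3S,5R)-2-methyl-2-[2-(phenylsulfinyl)ethyl]-3,5-di(prop-1-en-2-yl)cyclohexan-1-one F5 (both sulfur epimers). Thermal syn-elimination of the sulfoxide (toluene, CaCO3, 110 °C) gives dienone 6.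

3. Step 4. Both faces of the C9 ketone are hindered (axial C7 isopropenyl on α, axial C10 methyl next to the β trajectory), so kinetic protonation may give the axial 9α-alcohol and erode facial selectivity. Fallback, from 7 back to 8: the axial alcohol is made on purpose by hydride attack from the β face (LiBH(s-Bu)3, THF, −78 °C) to give 7-epi-eudesm-11-ene-4α,9α-diol F6. This is then epimerized to the equatorial alcohol by reversible hydride transfer under Meerwein–Ponndorf–Verley/Oppenauer equilibration (Al(OiPr)3, i-PrOH, trace acetone, reflux), giving 8.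

**Further compounds**

F1 | step 3 | (2S,3S,5R)-2-(but-3-en-1-yl)-2-methyl-3,5-di(prop-1-en-2-yl)cyclohexan-1-one | CC(=C)[C@H]1CC(=O)[C@@](C)(CCC=C)[C@H](C(C)=C)C1
F2 | step 3 | 7-epi-eudesma-3,11-dien-9-one | CC(=C)[C@H]1CC(=O)[C@@]2(C)CCC=C(C)[C@@H]2C1
F3 | step 3 | 7-epi-eudesma-3,11-dien-9β-ol | CC(=C)[C@H]1C[C@H](O)[C@@]2(C)CCC=C(C)[C@@H]2C1
F4 | step 3 | 3α,4α-epoxy-7-epi-eudesm-11-en-9β-ol | CC(=C)[C@H]1C[C@H](O)[C@@]2(C)CC[C@H]3O[C@@]3(C)[C@@H]2C1
F5 | step 2 | (2S,3S,5R)-2-methyl-2-[2-(phenylsulfinyl)ethyl]-3,5-di(prop-1-en-2-yl)cyclohexan-1-one | CC(=C)[C@H]1CC(=O)[C@@](C)(CCS(=O)c2ccccc2)[C@H](C(C)=C)C1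
F6 | step 4 | 7-epi-eudesm-11-ene-4α,9α-diol | CC(=C)[C@H]1C[C@@H](O)[C@@]2(C)CCC[C@@](C)(O)[C@@H]2C1
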